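**Plan**
1. Retrosynthesis: cut C11=C12 and C11′=C12′ (two Wittig bonds, C15 + C10 + C15), then in each C15 unit C9–C10 (vinyl addition) and C7=C8 (olefination at a ring C7 carbon), then in the ring C3–C4 and C5–C6.
2. Enabling feature: each end ring C1–C6 is a double-aldol array. The C5 carbinol is β to the C3 carbonyl (through C4) and β to C7 (through C6), and the gem-dimethyl carbon C1 sits symmetrically between C2–C3 and C6–C7. C3–C2–C1(Me2)–C6–C7 is therefore latent C2v-symmetric 3,3-dimethylglutaraldehyde, and C4–C5–C18 is acetone.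
3. Forward: one L-proline-mediated aldol/aldol [4+2] annulation of the dialdehyde with acetone forms C3–C4 and then closes the ring at C5–C6. It should give the (5R,6S) ring with C7 as a formyl group and C3 as a sacrificial carbinol.
4. This aldehyde is taken to the cis C15 phosphonium salt (HWE, vinyl addition, PPh3·HBr). A second portion is converted into the (5S,6S) ring by C5 inversion (ring enone, epoxide anti to the C6 substituent, reductive opening) and extended in the same way.
5. The two salts are joined in sequence to 2,7-dimethylocta-2,4,6-trienedial. Both C3 carbinols are oxidised last, so the dehydration-prone β-hydroxy ketones appear only in the final step.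
6. Stereochemistry: C6 of both rings and C5 of the cis ring come from the proline enamine transition states of the key step; C5 of the trans ring comes from substrate-controlled epoxidation; chain double bonds are E by stabilised olefination and final isomerisation.

Key step: step 3

Remarks on the chemistry: ring atoms are referred to by carotenoid numbering (C1 gem-dimethyl, C3 oxygenated, C5 carbinol, C6 bearing the chain, C7 the first chain carbon). Compounds 8 and 17 are mixtures of epimers at the side-chain carbinol (C9), a centre that is removed in the following step. The C3 carbinol centre is sacrificial. The 9E phosphonium salts 9 and 18 are expected as the major isomers and are enriched by crystallisation.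

**Step 1**
Reactants: 1 3,3-dimethylglutaric anhydride
Product: 2 3,3-dimethylpentane-1,5-diol
Conditions: LiAlH4, THF, 0 °C → reflux; Fieser work-up
Reagents that add atoms: none
Why: Hydride reduction of the cyclic anhydride (through the lactone) should give the symmetric 1,5-diol; no stereocentre is involved.

**Step 2**
Reactants: 2 3,3-dimethylpentane-1,5-diol
Product: 3 3,3-dimethylpentanedial
Conditions: (COCl)2, DMSO, CH2Cl2, −78 °C; Et3N; non-aqueous work-up, used at once
Reagents that add atoms: none
Why: Swern oxidation should stop cleanly at the dialdehyde, whose neopentyl-type α-carbons make self-aldolisation slow.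

**Step 3**
Reactants: 3 3,3-dimethylpentanedial; 4 acetone
Product: 6 (1S,2R,4S)-2,4-dihydroxy-2,6,6-trimethylcyclohexane-1-carbaldehyde, via keto-aldehyde 5 (not isolated)
Conditions: L-proline (30 mol %), acetone (20 equiv), DMSO, 4 °C → rt
Reagents that add atoms: none
Why: Proposed new method: L-proline converts acetone (in excess) into its enamine, which adds to one of the two homotopic formyl groups of 3 through the usual carboxylic-acid-hydrogen-bonded transition state to give (S)-aldol 5 (C3–C4 bond); 5 rests as its six-membered lactol, which shields it from a second acetone addition, and its formyl arm then forms the aldehyde enamine, whose C6 attacks the C5 methyl ketone in a 6-(enolexo)-exo-trig aldol closure (C5–C6 bond) that is helped by the gem-dimethyl (Thorpe–Ingold) effect. The closest known reaction types are the proline-catalysed direct aldol of acetone with aldehydes, the proline-catalysed 6-enolexo aldolisation of dicarbonyls (including aldehyde-enamine additions to ketone acceptors that give tertiary carbinols), and amine-catalysed [4+2] domino reactions in which a 1,5-dialdehyde is nucleophilic at one α-carbon and electrophilic at the other formyl group; joining the first two in one flask on a 1,5-dialdehyde is the untested element. C6 is set by the catalyst: the (E)-enamine of the formyl arm is attacked on the face syn to the proline carboxyl group, which for an α-carbon ranked CHO > carbinol carbon > alkyl corresponds to S. C5 is set by the chair-like closure: the ketone methyl stays equatorial because an axial methyl would be syn-axial to the axial C1 methyl, so the carbonyl oxygen is axial, gauche to C7 and within reach of the carboxylic acid proton, which gives the 5R carbinol cis to the formyl group; the C3 hydroxyl from the first aldol (S, catalyst-controlled) is equatorial in this chair, so the two catalyst-controlled events are matched. The step needs the aldehyde enamine to attack the ketone in preference to the internal ketone enamine attacking the formyl group (a [5+1] closure); the formyl group condenses with proline far faster than the hindered internal α-carbon of the ketone does, and the excess of acetone keeps ketone-enamine chemistry intermolecular. It also needs 3 to resist self-aldolisation, which the quaternary C1 next to both α-carbons secures.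

**Step 4**
Reactants: 6 (1S,2R,4S)-2,4-dihydroxy-2,6,6-trimethylcyclohexane-1-carbaldehyde
Product: 7 (3E)-4-[(1S,2R,4S)-2,4-dihydroxy-2,6,6-trimethylcyclohexyl]but-3-en-2-one
Conditions: diethyl (2-oxopropyl)phosphonate, LiCl, iPr2NEt, MeCN, 0 °C → rt
Reagents that add atoms: diethyl (2-oxopropyl)phosphonate, CCOP(=O)(CC(C)=O)OCC
Why: Horner–Wadsworth–Emmons olefination under Masamune–Roush conditions (amine base, LiCl) should give the E-enone without retro-aldol or epimerisation of the tertiary aldol.

**Step 5**
Reactants: 7 (3E)-4-[(1S,2R,4S)-2,4-dihydroxy-2,6,6-trimethylcyclohexyl]but-3-en-2-one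
Product: 8 (1S,3R,4S)-4-[(1E)-3-hydroxy-3-methylpenta-1,4-dien-1-yl]-3,5,5-trimethylcyclohexane-1,3-diol (C9 epimers)
Conditions: vinylmagnesium bromide (4.5 equiv), THF, −40 → 0 °C; aq. NH4Cl
Reagents that add atoms: vinylmagnesium bromide, C=C[Mg]Br
Why: Grignard 1,2-addition to the enone (the ionone → vinyl-ionol reaction) should give the doubly allylic tertiary carbinol; the excess reagent covers the two hydroxyl groups.

**Step 6**
Reactants: 8 (1S,3R,4S)-4-[(1E)-3-hydroxy-3-methylpenta-1,4-dien-1-yl]-3,5,5-trimethylcyclohexane-1,3-diol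
Product: 9 [(2E,4E)-5-[(1S,2R,4S)-2,4-dihydroxy-2,6,6-trimethylcyclohexyl]-3-methylpenta-2,4-dien-1-yl]triphenylphosphonium bromide
Conditions: PPh3·HBr, MeOH, 0 °C → rt; crystallisation
Reagents that add atoms: triphenylphosphine hydrobromide, Br.c1ccc(cc1)P(c1ccccc1)c1ccccc1
Why: Acid ionisation of the doubly allylic C9 carbinol and capture of the pentadienyl cation by PPh3 at the unhindered C11 terminus (SN1′ allylic transposition, the standard C15 Wittig-salt synthesis) should give the salt; the non-allylic ring hydroxyls should not ionise.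

**Step 7**
Reactants: 6 (1S,2R,4S)-2,4-dihydroxy-2,6,6-trimethylcyclohexane-1-carbaldehyde
Product: 10 (1R,3S,6S)-6-ethenyl-1,5,5-trimethylcyclohexane-1,3-diol
Conditions: Zn, CH2Br2, TiCl4, THF/CH2Cl2, 0 °C → rt
Reagents that add atoms: dibromomethane, BrCBr
Why: Takai–Lombardo methylenation with the non-basic Zn/Ti gem-dimetallic reagent should convert the hindered, base-sensitive aldol aldehyde into a vinyl group that masks C7 through the acid, base and reducing steps that follow.

**Step 8**
Reactants: 10 (1R,3S,6S)-6-ethenyl-1,5,5-trimethylcyclohexane-1,3-diol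
Product: 12 (4S)-4-ethenyl-3,5,5-trimethylcyclohex-2-en-1-one, via hydroxy ketone 11 (not isolated)
Conditions: Dess–Martin periodinane, CH2Cl2, rt; then TsOH·H2O (cat.), rt, same flask
Reagents that add atoms: none
Why: Dess–Martin oxidation should touch only the secondary C3 carbinol, and acid-catalysed dehydration of the resulting tertiary aldol should give the conjugated enone with C6 unchanged.

**Step 9**
Reactants: 12 (4S)-4-ethenyl-3,5,5-trimethylcyclohex-2-en-1-one
Product: 13 (1R,5S,6R)-5-ethenyl-4,4,6-trimethyl-7-oxabicyclo[4.1.0]heptan-2-one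
Conditions: 30 % aq. H2O2, NaOH (cat.), MeOH, 0 °C
Reagents that add atoms: hydrogen peroxide, OO
Why: Weitz–Scheffer nucleophilic epoxidation: hydroperoxide should add to C5 anti to the vinyl group on the adjacent C6 (as conjugate additions to 4-substituted cyclohexenones do) and the enolate closes on the same face, so the epoxide oxygen is trans to C7, while the isolated vinyl group is inert.

**Step 10**
Reactants: 13 (1R,5S,6R)-5-ethenyl-4,4,6-trimethyl-7-oxabicyclo[4.1.0]heptan-2-one
Product: 15 (1S,3R,6S)-6-ethenyl-1,5,5-trimethylcyclohexane-1,3-diol, via trans-hydroxy ketone 14 (not isolated)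
Conditions: (PhSe)2, NaBH4, EtOH, then AcOH, 0 °C → rt; solvent exchange; Me4NBH(OAc)3, MeCN/AcOH, −20 °C
Reagents that add atoms: none
Why: Benzeneselenolate reduction of the α,β-epoxy ketone cleaves only the C4–O bond, so the C5 carbinol keeps the epoxide configuration (OH trans to vinyl), and the hydroxyl-directed triacetoxyborohydride reduction (Evans–Saksena) then delivers hydride from the C5 oxygen to give the 1,3-anti diol as a single C3 epimer.

**Step 11**
Reactants: 15 (1S,3R,6S)-6-ethenyl-1,5,5-trimethylcyclohexane-1,3-diol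
Product: 16 (3E)-4-[(1S,2S,4R)-2,4-dihydroxy-2,6,6-trimethylcyclohexyl]but-3-en-2-one
Conditions: methyl vinyl ketone (5 equiv), Hoveyda–Grubbs 2nd-generation catalyst (10 mol %), CH2Cl2, 40 °C
Reagents that add atoms: methyl vinyl ketone, CC(=O)C=C
Why: Olefin cross-metathesis of a hindered terminal alkene that cannot homodimerise with an excess of an electron-poor partner should give the E-enone and ethene.

**Step 12**
Reactants: 16 (3E)-4-[(1S,2S,4R)-2,4-dihydroxy-2,6,6-trimethylcyclohexyl]but-3-en-2-one
Product: 17 (1R,3S,4S)-4-[(1E)-3-hydroxy-3-methylpenta-1,4-dien-1-yl]-3,5,5-trimethylcyclohexane-1,3-diol (C9 epimers)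
Conditions: vinylmagnesium bromide (4.5 equiv), THF, −40 → 0 °C; aq. NH4Cl
Reagents that add atoms: vinylmagnesium bromide, C=C[Mg]Br
Why: Grignard 1,2-addition to the enone, as in step 5.

**Step 13**
Reactants: 17 (1R,3S,4S)-4-[(1E)-3-hydroxy-3-methylpenta-1,4-dien-1-yl]-3,5,5-trimethylcyclohexane-1,3-diol
Product: 18 [(2E,4E)-5-[(1S,2S,4R)-2,4-dihydroxy-2,6,6-trimethylcyclohexyl]-3-methylpenta-2,4-dien-1-yl]triphenylphosphonium bromide
Conditions: PPh3·HBr, MeOH, 0 °C → rt; crystallisation
Reagents that add atoms: triphenylphosphine hydrobromide, Br.c1ccc(cc1)P(c1ccccc1)c1ccccc1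
Why: SN1′ phosphonium salt formation by allylic transposition, as in step 6.

**Step 14**
Reactants: 9 [(2E,4E)-5-[(1S,2R,4S)-2,4-dihydroxy-2,6,6-trimethylcyclohexyl]-3-methylpenta-2,4-dien-1-yl]triphenylphosphonium bromide; 19 (2E,4E,6E)-2,7-dimethylocta-2,4,6-trienedial
Product: 20 (2E,4E,6E,8E,10E,12E)-13-[(1S,2R,4S)-2,4-dihydroxy-2,6,6-trimethylcyclohexyl]-2,7,11-trimethyltrideca-2,4,6,8,10,12-hexaenal
Conditions: 19 (3 equiv), NaOMe, CH2Cl2/MeOH, −10 °C → rt, slow addition of 9; then I2 (cat.), CH2Cl2, daylight
Reagents that add atoms: none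
Why: Wittig olefination with the symmetric dialdehyde in excess should give mono-olefination at C11=C12, and iodine-catalysed equilibration should bring the new double bond to E.

**Step 15**
Reactants: 20 (2E,4E,6E,8E,10E,12E)-13-[(1S,2R,4S)-2,4-dihydroxy-2,6,6-trimethylcyclohexyl]-2,7,11-trimethyltrideca-2,4,6,8,10,12-hexaenal; 18 [(2E,4E)-5-[(1S,2S,4R)-2,4-dihydroxy-2,6,6-trimethylcyclohexyl]-3-methylpenta-2,4-dien-1-yl]triphenylphosphonium bromide
Product: 21 (3S,5R,6S,3′R,5′S,6′S)-5,6,5′,6′-tetrahydro-β,β-carotene-3,5,3′,5′-tetrol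
Conditions: 18 (1.5 equiv), NaOMe, CH2Cl2/MeOH, rt; then reflux in EtOH under Ar (Z → E)
Reagents that add atoms: none
Why: The second Wittig olefination forms C11′=C12′ and thermal equilibration should give the all-E C40 tetrol; free secondary and tertiary hydroxyls are tolerated, as in standard C15 + C10 + C15 carotenoid assembly.

**Step 16**
Reactants: 21 (3S,5R,6S,3′R,5′S,6′S)-5,6,5′,6′-tetrahydro-β,β-carotene-3,5,3′,5′-tetrol
Product: 22 (5R,6S,5′S,6′S)-5,5′-dihydroxy-5,6,5′,6′-tetrahydro-β,β-carotene-3,3′-dione (target)
Conditions: Dess–Martin periodinane (3 equiv), NaHCO3, CH2Cl2, 0 °C, dark, Ar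
Reagents that add atoms: none
Why: Buffered Dess–Martin oxidation should convert the two secondary C3 carbinols into ketones while leaving the tertiary carbinols and the polyene alone, and its neutral conditions should avoid dehydration of the new β-hydroxy ketones.

**Compound list**
1 | 3,3-dimethylglutaric anhydride | CC1(C)CC(=O)OC(=O)C1 | starting material
2 | 3,3-dimethylpentane-1,5-diol | OCCC(C)(C)CCO | intermediate
3 | 3,3-dimethylpentanedial | O=CCC(C)(C)CC=O | intermediate
4 | acetone | CC(C)=O | starting material
5 | (5S)-5-hydroxy-3,3-dimethyl-7-oxooctanal (open form of its δ-lactol) | CC(=O)C[C@@H](O)CC(C)(C)CC=O | intermediate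
6 | (1S,2R,4S)-2,4-dihydroxy-2,6,6-trimethylcyclohexane-1-carbaldehyde | O=C[C@H]1C(C)(C)C[C@H](O)C[C@@]1(C)O | intermediate
7 | (3E)-4-[(1S,2R,4S)-2,4-dihydroxy-2,6,6-trimethylcyclohexyl]but-3-en-2-one | CC(=O)/C=C/[C@H]1C(C)(C)C[C@H](O)C[C@@]1(C)O | intermediate
8 | (1S,3R,4S)-4-[(1E)-3-hydroxy-3-methylpenta-1,4-dien-1-yl]-3,5,5-trimethylcyclohexane-1,3-diol (C9 epimers) | C=CC(C)(O)/C=C/[C@H]1C(C)(C)C[C@H](O)C[C@@]1(C)O | intermediate
9 | [(2E,4E)-5-[(1S,2R,4S)-2,4-dihydroxy-2,6,6-trimethylcyclohexyl]-3-methylpenta-2,4-dien-1-yl]triphenylphosphonium bromide | [Br-].c1ccccc1[P+](c1ccccc1)(c1ccccc1)C/C=C(C)/C=C/[C@H]1C(C)(C)C[C@H](O)C[C@@]1(C)O | intermediate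
10 | (1R,3S,6S)-6-ethenyl-1,5,5-trimethylcyclohexane-1,3-diol | C=C[C@H]1C(C)(C)C[C@H](O)C[C@@]1(C)O | intermediate
11 | (3R,4S)-4-ethenyl-3-hydroxy-3,5,5-trimethylcyclohexan-1-one | C=C[C@H]1C(C)(C)CC(=O)C[C@@]1(C)O | intermediate
12 | (4S)-4-ethenyl-3,5,5-trimethylcyclohex-2-en-1-one | C=C[C@H]1C(C)(C)CC(=O)C=C1C | intermediate
13 | (1R,5S,6R)-5-ethenyl-4,4,6-trimethyl-7-oxabicyclo[4.1.0]heptan-2-one | C=C[C@H]1C(C)(C)CC(=O)[C@@H]2O[C@]12C | intermediate
14 | (3S,4S)-4-ethenyl-3-hydroxy-3,5,5-trimethylcyclohexan-1-one | C=C[C@H]1C(C)(C)CC(=O)C[C@]1(C)O | intermediate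
15 | (1S,3R,6S)-6-ethenyl-1,5,5-trimethylcyclohexane-1,3-diol | C=C[C@H]1C(C)(C)C[C@@H](O)C[C@]1(C)O | intermediate
16 | (3E)-4-[(1S,2S,4R)-2,4-dihydroxy-2,6,6-trimethylcyclohexyl]but-3-en-2-one | CC(=O)/C=C/[C@H]1C(C)(C)C[C@@H](O)C[C@]1(C)O | intermediate
17 | (1R,3S,4S)-4-[(1E)-3-hydroxy-3-methylpenta-1,4-dien-1-yl]-3,5,5-trimethylcyclohexane-1,3-diol (C9 epimers) | C=CC(C)(O)/C=C/[C@H]1C(C)(C)C[C@@H](O)C[C@]1(C)O | intermediate
18 | [(2E,4E)-5-[(1S,2S,4R)-2,4-dihydroxy-2,6,6-trimethylcyclohexyl]-3-methylpenta-2,4-dien-1-yl]triphenylphosphonium bromide | [Br-].c1ccccc1[P+](c1ccccc1)(c1ccccc1)C/C=C(C)/C=C/[C@H]1C(C)(C)C[C@@H](O)C[C@]1(C)O | intermediate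
19 | (2E,4E,6E)-2,7-dimethylocta-2,4,6-trienedial | O=C/C(C)=C/C=C/C=C(C)/C=O | starting material
20 | (2E,4E,6E,8E,10E,12E)-13-[(1S,2R,4S)-2,4-dihydroxy-2,6,6-trimethylcyclohexyl]-2,7,11-trimethyltrideca-2,4,6,8,10,12-hexaenal | O=C/C(C)=C/C=C/C=C(C)/C=C/C=C(C)/C=C/[C@H]1C(C)(C)C[C@H](O)C[C@@]1(C)O | intermediate
21 | (3S,5R,6S,3′R,5′S,6′S)-5,6,5′,6′-tetrahydro-β,β-carotene-3,5,3′,5′-tetrol | CC(/C=C/C=C(C)/C=C/[C@H]1C(C)(C)C[C@@H](O)C[C@]1(C)O)=C\C=C\C=C(C)\C=C\C=C(C)\C=C\[C@H]1C(C)(C)C[C@H](O)C[C@@]1(C)O | intermediate
22 | (5R,6S,5′S,6′S)-5,5′-dihydroxy-5,6,5′,6′-tetrahydro-β,β-carotene-3,3′-dione | CC(/C=C/C=C(C)/C=C/[C@H]1C(C)(C)CC(=O)C[C@]1(C)O)=C\C=C\C=C(C)\C=C\C=C(C)\C=C\[C@H]1C(C)(C)CC(=O)C[C@@]1(C)O | target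

**Totals**
Total step count: 16. Longest linear sequence: 12 steps (steps 1, 2, 3, 7, 8, 9, 10, 11, 12, 13, 15, 16).

**Steps most likely to fail**

Step 3 (proposed new method). The intermolecular aldol may leak into aldol condensation or double addition. The ring-closing aldol onto the ketone may be slow or reversible. The internal ketone enamine may close onto the formyl arm instead. The two faces of the ketone may be poorly differentiated. Fallback, using known reactions one at a time: dialdehyde 3, used in excess, is mono-methylenated with methylenetriphenylphosphorane to 3,3-dimethylhex-5-enal F1. The established L-proline-catalysed aldol of acetone with this single aldehyde gives (4S)-4-hydroxy-6,6-dimethylnon-8-en-2-one F2. Ozonolysis with Me2S work-up releases the second formyl group and gives keto-aldehyde 5 as an isolated compound (lactol form). This is closed by the known 6-enolexo aldolisation, either with L-proline or with pyrrolidinium acetate under thermodynamic control, where the C3 carbinol already in place holds the chair with its hydroxyl equatorial. The route is rejoined at 6.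

Step 9. Reversible γ-deprotonation at C6 under alkaline peroxide may erode the C6 configuration or move the vinyl double bond into conjugation, and face selection at the hindered C5 may be incomplete. Fallback: enone 12 undergoes copper-catalysed conjugate borylation (B2pin2, CuCl/N-heterocyclic carbene, NaOtBu cat., MeOH, THF) anti to the vinyl group to give (3R,4R)-4-ethenyl-3,5,5-trimethyl-3-(4,4,5,5-tetramethyl-1,3,2-dioxaborolan-2-yl)cyclohexan-1-one F3. Oxidation with NaBO3·4H2O proceeds with retention and gives hydroxy ketone 14, which re-enters the route at the second stage of step 10.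

Step 11. Cross-metathesis at a vinyl group flanked by two fully substituted carbons may be too slow, so that the catalyst decays before conversion. Fallback: ozonolysis of 15 (O3, CH2Cl2/MeOH, −78 °C; Me2S) gives (1S,2S,4R)-2,4-dihydroxy-2,6,6-trimethylcyclohexane-1-carbaldehyde F4. Horner–Wadsworth–Emmons olefination under the conditions of step 4 then gives 16, where the route is rejoined.

**Further compounds**
F1 | step 3 | 3,3-dimethylhex-5-enal | C=CCC(C)(C)CC=O
F2 | step 3 | (4S)-4-hydroxy-6,6-dimethylnon-8-en-2-one | CC(=O)C[C@@H](O)CC(C)(C)CC=C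
F3 | step 9 | (3R,4R)-4-ethenyl-3,5,5-trimethyl-3-(4,4,5,5-tetramethyl-1,3,2-dioxaborolan-2-yl)cyclohexan-1-one | C=C[C@H]1C(C)(C)CC(=O)C[C@]1(C)B1OC(C)(C)C(C)(C)O1
F4 | step 11 | (1S,2S,4R)-2,4-dihydroxy-2,6,6-trimethylcyclohexane-1-carbaldehyde | O=C[C@H]1C(C)(C)C[C@@H](O)C[C@]1(C)O
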